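**Retrosynthetic overview**

1. Target ⇐ desilylation at O1 and double acetylation of a C8,C13-diol ⇐ bicyclic 8-hydroxy butenolide with silyl ethers on O1 and O13.
2. Key disconnection: the C7–C8 bond of ring A (ten-membered carbocycle) together with the C6–O bond of ring B (butenolide) ⇒ an acyclic 2,3-allenoic acid carrying a C8 aldehyde; forward, one palladium event closes ring B first and ring A second.
3. Enabling feature: ring B (O–C6–C7=C11–C12=O) is the cycloisomer of a 2,3-allenoic acid (C12 acid on C11=C7=C6). Oxypalladation puts the metal on C7, the ring-fusion carbon bonded to the C8 carbinol (an aldehyde in the precursor), and the C6 centre is stored in the allene axis.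
4. Allenoic acid ⇐ anti-SN2' carbonylation (zerovalent palladium, CO, water) of a 6S allylic/propargylic carbonate ⇐ CBS reduction of an ynone ⇐ Z-enal + silyl propargyl ether (C7, C11, C13).
5. C1–C6 with the Z C4=C5 bond and C15 ⇐ neryl acetate (oxidative cleavage to the C1 aldehyde); C8–C10 and C14 ⇐ but-3-yn-1-ol via a 2-iodoalkene and Nozaki–Hiyama–Kishi coupling, C1 set by CBS reduction of the derived enone.

Key step: step 17

Remark: the SMILES fixes C4=C5 as Z (C3 and C6 cis), so the C1–C6 unit is taken from neryl acetate; positions are given in germacrane numbering (C1–C15) throughout.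

**Route**

Step 1
Reactants: 1 neryl acetate
Product: 3 (2Z)-3-methyl-6-oxohex-2-en-1-yl acetate, via 6,7-epoxyneryl acetate 2 (not isolated)
Conditions: mCPBA, CH2Cl2, 0 °C; then H5IO6, THF/H2O, 0 °C to rt
Reagents that add atoms: mCPBA, O=C(OO)c1cccc(Cl)c1
Why: Prilezhaev epoxidation should take the electron-rich C1=C10 alkene (the C4=C5 alkene is deactivated by the allylic acetate), and periodic acid then opens and cleaves the epoxide (Malaprade-type glycol cleavage) to the C1 aldehyde without touching the Z alkene.

Step 2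
Reactants: 4 but-3-yn-1-ol
Product: 5 3-iodobut-3-en-1-ol
Conditions: NaI, Me3SiCl, H2O, MeCN, rt
Reagents that add atoms: sodium iodide, [Na+].[I-]
Why: Markovnikov hydroiodination of the terminal alkyne by hydrogen iodide generated in the flask should give the 2-iodoalkene that will become C10 (with C14, C9 and C8).

Step 3
Reactants: 5 3-iodobut-3-en-1-ol
Product: 6 triethyl[(3-iodobut-3-en-1-yl)oxy]silane
Conditions: Et3SiCl, imidazole, CH2Cl2, 0 °C
Reagents that add atoms: chlorotriethylsilane, CC[Si](Cl)(CC)CC
Why: Silyl ether formation masks the primary alcohol (the future C8 aldehyde) with the most labile of the three silyl groups used, and the alkenyl iodide is inert.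

Step 4
Reactants: 3 (2Z)-3-methyl-6-oxohex-2-en-1-yl acetate; 6 triethyl[(3-iodobut-3-en-1-yl)oxy]silane
Product: 8 (2Z)-6-hydroxy-3-methyl-7-methylidene-9-(triethylsilyloxy)non-2-en-1-yl acetate (both C1 epimers), via alkenylchromium dichloride 7 (not isolated)
Conditions: CrCl2, NiCl2 (2 mol%), DMF, rt
Reagents that add atoms: none
Why: Nozaki–Hiyama–Kishi coupling forms the C1–C10 bond by nickel-catalysed generation of the alkenylchromium and its chemoselective 1,2-addition to the aldehyde in the presence of the acetate; C1 is formed without control and is erased in step 5.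

Step 5
Reactants: 8 (2Z)-6-hydroxy-3-methyl-7-methylidene-9-(triethylsilyloxy)non-2-en-1-yl acetate
Product: 9 (2Z)-3-methyl-7-methylidene-6-oxo-9-(triethylsilyloxy)non-2-en-1-yl acetate
Conditions: Dess–Martin periodinane, CH2Cl2, 0 °C to rt
Reagents that add atoms: none
Why: Dess–Martin oxidation of the secondary allylic alcohol should give the α-methylene ketone under mild conditions that leave the silyl ether, the acetate and the Z alkene alone.

Step 6
Reactants: 9 (2Z)-3-methyl-7-methylidene-6-oxo-9-(triethylsilyloxy)non-2-en-1-yl acetate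
Product: 10 (2Z,6R)-6-hydroxy-3-methyl-7-methylidene-9-(triethylsilyloxy)non-2-en-1-yl acetate
Conditions: (S)-2-methyl-CBS-oxazaborolidine (20 mol%), catecholborane, toluene, −78 °C
Reagents that add atoms: none
Why: In this Corey–Bakshi–Shibata reduction the α-branched alkenyl flank (C10) acts as the large group and the C2 methylene chain as the small one, so the (S)-catalyst should deliver hydride to the face that gives the 1R carbinol (6R in the name of 10).

Step 7
Reactants: 10 (2Z,6R)-6-hydroxy-3-methyl-7-methylidene-9-(triethylsilyloxy)non-2-en-1-yl acetate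
Product: 11 (2Z,6R)-6-(tert-butyldimethylsilyloxy)-3-methyl-7-methylidene-9-(triethylsilyloxy)non-2-en-1-yl acetate
Conditions: t-BuMe2SiCl, imidazole, DMF, rt
Reagents that add atoms: tert-butyldimethylsilyl chloride, CC(C)(C)[Si](C)(C)Cl
Why: Silyl ether formation protects the C1 carbinol until the last step with a group that outlasts the triethylsilyl ether on O8.

Step 8
Reactants: 11 (2Z,6R)-6-(tert-butyldimethylsilyloxy)-3-methyl-7-methylidene-9-(triethylsilyloxy)non-2-en-1-yl acetate
Product: 12 (2Z,6R)-6-(tert-butyldimethylsilyloxy)-3-methyl-7-methylidene-9-(triethylsilyloxy)non-2-en-1-ol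
Conditions: i-Bu2AlH, CH2Cl2, −78 °C
Reagents that add atoms: none
Why: Reductive ester cleavage by the aluminium hydride at low temperature should free the C6 allylic alcohol without touching either silyl ether.

Step 9
Reactants: 12 (2Z,6R)-6-(tert-butyldimethylsilyloxy)-3-methyl-7-methylidene-9-(triethylsilyloxy)non-2-en-1-ol
Product: 13 (2Z,6R)-6-(tert-butyldimethylsilyloxy)-3-methyl-7-methylidene-9-(triethylsilyloxy)non-2-enal
Conditions: MnO2, CH2Cl2, rt
Reagents that add atoms: none
Why: Allylic oxidation with activated MnO2 is neutral and should give the Z-enal without Z to E isomerisation.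

Step 10
Reactants: 13 (2Z,6R)-6-(tert-butyldimethylsilyloxy)-3-methyl-7-methylidene-9-(triethylsilyloxy)non-2-enal; 14 tert-butyldimethyl(prop-2-yn-1-yloxy)silane
Product: 16 (5Z,9R)-1,9-bis(tert-butyldimethylsilyloxy)-6-methyl-10-methylidene-12-(triethylsilyloxy)dodec-5-en-2-yn-4-ol (both C6 epimers), via lithium acetylide 15 (not isolated)
Conditions: n-BuLi, THF, −78 °C; then 13, −78 °C
Reagents that add atoms: none
Why: 1,2-Addition of the lithium acetylide to the enal (acetylide addition) brings in C7, C11 and C13; the uncontrolled C6 carbinol is erased in step 11.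

Step 11
Reactants: 16 (5Z,9R)-1,9-bis(tert-butyldimethylsilyloxy)-6-methyl-10-methylidene-12-(triethylsilyloxy)dodec-5-en-2-yn-4-ol
Product: 17 (5Z,9R)-1,9-bis(tert-butyldimethylsilyloxy)-6-methyl-10-methylidene-12-(triethylsilyloxy)dodec-5-en-2-yn-4-one
Conditions: MnO2, CH2Cl2, rt
Reagents that add atoms: none
Why: MnO2 oxidation of the doubly activated (allylic and propargylic) carbinol should give the cross-conjugated ynone under neutral conditions that keep the Z alkene.

Step 12
Reactants: 17 (5Z,9R)-1,9-bis(tert-butyldimethylsilyloxy)-6-methyl-10-methylidene-12-(triethylsilyloxy)dodec-5-en-2-yn-4-one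
Product: 18 (4S,5Z,9R)-1,9-bis(tert-butyldimethylsilyloxy)-6-methyl-10-methylidene-12-(triethylsilyloxy)dodec-5-en-2-yn-4-ol
Conditions: (S)-2-methyl-CBS-oxazaborolidine, catecholborane, toluene, −78 °C
Reagents that add atoms: none
Why: In this Corey–Bakshi–Shibata reduction the Z-alkenyl flank with its cis methylene substituent is taken as the large group and the slim alkynyl flank as the small one, so the (S)-catalyst should give the 6S propargylic alcohol (4S in the name of 18).

Step 13
Reactants: 18 (4S,5Z,9R)-1,9-bis(tert-butyldimethylsilyloxy)-6-methyl-10-methylidene-12-(triethylsilyloxy)dodec-5-en-2-yn-4-ol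
Product: 19 (4S,5Z,9R)-1,9-bis(tert-butyldimethylsilyloxy)-6-methyl-10-methylidene-12-(triethylsilyloxy)dodec-5-en-2-yn-4-yl methyl carbonate
Conditions: ClCO2Me, pyridine, DMAP (cat.), CH2Cl2, 0 °C
Reagents that add atoms: methyl chloroformate, COC(=O)Cl
Why: O-Acylation (carbonate formation) turns the C6 hydroxyl into the leaving group for the SN2' step without ionising the sensitive carbinol; the crude carbonate is used directly.

Step 14
Reactants: 19 (4S,5Z,9R)-1,9-bis(tert-butyldimethylsilyloxy)-6-methyl-10-methylidene-12-(triethylsilyloxy)dodec-5-en-2-yn-4-yl methyl carbonate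
Product: 20 (Ra,5Z,9R)-9-(tert-butyldimethylsilyloxy)-2-[(tert-butyldimethylsilyloxy)methyl]-6-methyl-10-methylidene-12-(triethylsilyloxy)dodeca-2,3,5-trienoic acid
Conditions: Pd(PPh3)4 (5 mol%), CO (1 atm), THF/H2O, 0 °C to rt
Reagents that add atoms: carbon monoxide, [C-]#[O+]; water, O
Why: In this palladium-catalysed carbonylation of a propargylic carbonate, zerovalent palladium attacks C11 anti to the leaving carbonate (SN2'), CO inserts and water cleaves the acylpalladium, so the 6S centre is relayed to the (Ra) allene axis (centre-to-axis chirality transfer) and C12 is installed on C11; the O13 silyl ether is not a leaving group, which prevents a second SN2' event.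

Step 15
Reactants: 20 (Ra,5Z,9R)-9-(tert-butyldimethylsilyloxy)-2-[(tert-butyldimethylsilyloxy)methyl]-6-methyl-10-methylidene-12-(triethylsilyloxy)dodeca-2,3,5-trienoic acid
Product: 21 (Ra,5Z,9R)-9-(tert-butyldimethylsilyloxy)-2-[(tert-butyldimethylsilyloxy)methyl]-12-hydroxy-6-methyl-10-methylidene-dodeca-2,3,5-trienoic acid
Conditions: PPTS (cat.), MeOH/CH2Cl2, 0 °C
Reagents that add atoms: none
Why: Acid-catalysed methanolysis (selective desilylation) should remove the primary triethylsilyl ether much faster than the primary and the secondary tert-butyldimethylsilyl ethers.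

Step 16
Reactants: 21 (Ra,5Z,9R)-9-(tert-butyldimethylsilyloxy)-2-[(tert-butyldimethylsilyloxy)methyl]-12-hydroxy-6-methyl-10-methylidene-dodeca-2,3,5-trienoic acid
Product: 22 (Ra,5Z,9R)-9-(tert-butyldimethylsilyloxy)-2-[(tert-butyldimethylsilyloxy)methyl]-6-methyl-10-methylidene-12-oxododeca-2,3,5-trienoic acid
Conditions: Dess–Martin periodinane, CH2Cl2, 0 °C; crude product used at once below rt
Reagents that add atoms: none
Why: Dess–Martin oxidation gives the β,γ-unsaturated C8 aldehyde under non-basic conditions that should avoid migration of the C10=C14 bond into conjugation, and the allene tolerates the reagent.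

Step 17
Reactants: 22 (Ra,5Z,9R)-9-(tert-butyldimethylsilyloxy)-2-[(tert-butyldimethylsilyloxy)methyl]-6-methyl-10-methylidene-12-oxododeca-2,3,5-trienoic acid
Product: 24 (1R,6R,8S)-8-hydroxy-1,13-bis(tert-butyldimethylsilyloxy)germacra-4Z,7(11),10(14)-trien-6,12-olide, via alkenylpalladium acetate 23 (not isolated)
Conditions: Pd(OAc)2 (10 mol%), 2,2'-bipyridine (12 mol%), 4 Å molecular sieves, 1,4-dioxane (0.002 M), 25 to 50 °C
Reagents that add atoms: none
Why: Proposed new method: Pd(OAc)2 exchanges acetate for the carboxylate of 22 and divalent palladium binds the distal C6=C7 bond of the allene, the carboxylate oxygen adds anti at C6 (5-endo closure of ring B) to leave the C7–Pd bond of 23, and this bipyridine-bound alkenylpalladium inserts the tethered C8 aldehyde (10-exo-trig closure of ring A through the new C7–C8 bond) before acetic acid protonates the palladium alkoxide and returns Pd(OAc)2. The closest known reaction types are the divalent-palladium coupling-cyclisation of 2,3-allenoic acids, in which the same 4-furanonylpalladium species is trapped by allyl halides and alkenes, and the bipyridine/Pd(OAc)2 tandem nucleopalladation and carbonyl insertion of alkynes bearing a tethered aldehyde (five- and six-membered rings); the merger of the two and the ten-membered ring size are new. C6 is controlled by axis-to-centre chirality transfer, because the oxygen can enter only in the plane of the carboxyl group, so the (Ra) axis gives 6R. C8 is controlled by the C6 centre through the ring-closing geometry: with C5 and C9 on opposite faces of the flat butenolide and the C8–H bond eclipsing C11–C13 (allylic 1,3-strain), the oxygen should be placed as in 8S. The step needs carbonyl insertion to outrun protonolysis of 23 and needs the carboxylate, not an alkene, to attack the allene: the Z C4=C5 bond next to C6 turns the chain back over the butenolide and holds the aldehyde near C7, the carboxyl group on C11 can reach only C6, and the chelating ligand with acetic acid as the only weak proton source should slow protonolysis.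

Step 18
Reactants: 24 (1R,6R,8S)-8-hydroxy-1,13-bis(tert-butyldimethylsilyloxy)germacra-4Z,7(11),10(14)-trien-6,12-olide
Product: 25 (1R,6R,8S)-8,13-dihydroxy-1-(tert-butyldimethylsilyloxy)germacra-4Z,7(11),10(14)-trien-6,12-olide
Conditions: HF·pyridine, pyridine, THF, 0 °C
Reagents that add atoms: none
Why: Buffered fluoride desilylation should cleave the primary allylic silyl ether on O13 selectively over the hindered secondary one on O1; the C8 hydroxyl is trans to C12 across C7=C11 and cannot translactonise.

Step 19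
Reactants: 25 (1R,6R,8S)-8,13-dihydroxy-1-(tert-butyldimethylsilyloxy)germacra-4Z,7(11),10(14)-trien-6,12-olide
Product: 26 (1R,6R,8S)-8,13-diacetoxy-1-(tert-butyldimethylsilyloxy)germacra-4Z,7(11),10(14)-trien-6,12-olide
Conditions: Ac2O, pyridine, DMAP (cat.), CH2Cl2, 0 °C to rt
Reagents that add atoms: acetic anhydride, CC(=O)OC(C)=O
Why: DMAP-catalysed acetylation esterifies the C8 and C13 hydroxyls in one operation while O1 stays silylated.

Step 20
Reactants: 26 (1R,6R,8S)-8,13-diacetoxy-1-(tert-butyldimethylsilyloxy)germacra-4Z,7(11),10(14)-trien-6,12-olide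
Product: 27 8α,13-diacetoxy-1β-hydroxygermacra-4,7(11),10(14)-trien-6α,12-olide
Conditions: HF·pyridine, THF, 0 °C to rt
Reagents that add atoms: none
Why: Fluoride desilylation under acidic, non-nucleophilic conditions should free the C1 hydroxyl without acetate migration or lactone opening.

**Compound list**

1 | neryl acetate, (2Z)-3,7-dimethylocta-2,6-dien-1-yl acetate | CC(C)=CCC/C(C)=C\COC(C)=O | starting material
2 | 6,7-epoxyneryl acetate, (2Z)-5-(3,3-dimethyloxiran-2-yl)-3-methylpent-2-en-1-yl acetate (racemic) | CC1(C)OC1CC/C(C)=C\COC(C)=O | intermediate (not isolated)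
3 | (2Z)-3-methyl-6-oxohex-2-en-1-yl acetate | O=CCC/C(C)=C\COC(C)=O | intermediate
4 | but-3-yn-1-ol | C#CCCO | starting material
5 | 3-iodobut-3-en-1-ol | C=C(I)CCO | intermediate
6 | triethyl[(3-iodobut-3-en-1-yl)oxy]silane | C=C(I)CCO[Si](CC)(CC)CC | intermediate
7 | [4-(triethylsilyloxy)but-1-en-2-yl]chromium dichloride (trivalent chromium, solvent ligands not drawn) | C=C([Cr](Cl)Cl)CCO[Si](CC)(CC)CC | intermediate (not isolated)
8 | (2Z)-6-hydroxy-3-methyl-7-methylidene-9-(triethylsilyloxy)non-2-en-1-yl acetate (both C1 epimers) | CC[Si](CC)(CC)OCCC(=C)C(O)CC/C(C)=C\COC(C)=O | intermediate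
9 | (2Z)-3-methyl-7-methylidene-6-oxo-9-(triethylsilyloxy)non-2-en-1-yl acetate | CC[Si](CC)(CC)OCCC(=C)C(=O)CC/C(C)=C\COC(C)=O | intermediate
10 | (2Z,6R)-6-hydroxy-3-methyl-7-methylidene-9-(triethylsilyloxy)non-2-en-1-yl acetate | CC[Si](CC)(CC)OCCC(=C)[C@H](O)CC/C(C)=C\COC(C)=O | intermediate
11 | (2Z,6R)-6-(tert-butyldimethylsilyloxy)-3-methyl-7-methylidene-9-(triethylsilyloxy)non-2-en-1-yl acetate | CC[Si](CC)(CC)OCCC(=C)[C@H](O[Si](C)(C)C(C)(C)C)CC/C(C)=C\COC(C)=O | intermediate
12 | (2Z,6R)-6-(tert-butyldimethylsilyloxy)-3-methyl-7-methylidene-9-(triethylsilyloxy)non-2-en-1-ol | CC[Si](CC)(CC)OCCC(=C)[C@H](O[Si](C)(C)C(C)(C)C)CC/C(C)=C\CO | intermediate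
13 | (2Z,6R)-6-(tert-butyldimethylsilyloxy)-3-methyl-7-methylidene-9-(triethylsilyloxy)non-2-enal | CC[Si](CC)(CC)OCCC(=C)[C@H](O[Si](C)(C)C(C)(C)C)CC/C(C)=C\C=O | intermediate
14 | tert-butyldimethyl(prop-2-yn-1-yloxy)silane | C#CCO[Si](C)(C)C(C)(C)C | starting material
15 | lithium 3-(tert-butyldimethylsilyloxy)prop-1-yn-1-ide | [Li]C#CCO[Si](C)(C)C(C)(C)C | intermediate (not isolated)
16 | (5Z,9R)-1,9-bis(tert-butyldimethylsilyloxy)-6-methyl-10-methylidene-12-(triethylsilyloxy)dodec-5-en-2-yn-4-ol (both C6 epimers) | CC[Si](CC)(CC)OCCC(=C)[C@H](O[Si](C)(C)C(C)(C)C)CC/C(C)=C\C(O)C#CCO[Si](C)(C)C(C)(C)C | intermediate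
17 | (5Z,9R)-1,9-bis(tert-butyldimethylsilyloxy)-6-methyl-10-methylidene-12-(triethylsilyloxy)dodec-5-en-2-yn-4-one | CC[Si](CC)(CC)OCCC(=C)[C@H](O[Si](C)(C)C(C)(C)C)CC/C(C)=C\C(=O)C#CCO[Si](C)(C)C(C)(C)C | intermediate
18 | (4S,5Z,9R)-1,9-bis(tert-butyldimethylsilyloxy)-6-methyl-10-methylidene-12-(triethylsilyloxy)dodec-5-en-2-yn-4-ol | CC[Si](CC)(CC)OCCC(=C)[C@H](O[Si](C)(C)C(C)(C)C)CC/C(C)=C\[C@H](O)C#CCO[Si](C)(C)C(C)(C)C | intermediate
19 | (4S,5Z,9R)-1,9-bis(tert-butyldimethylsilyloxy)-6-methyl-10-methylidene-12-(triethylsilyloxy)dodec-5-en-2-yn-4-yl methyl carbonate | CC[Si](CC)(CC)OCCC(=C)[C@H](O[Si](C)(C)C(C)(C)C)CC/C(C)=C\[C@H](OC(=O)OC)C#CCO[Si](C)(C)C(C)(C)C | intermediate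
20 | (Ra,5Z,9R)-9-(tert-butyldimethylsilyloxy)-2-[(tert-butyldimethylsilyloxy)methyl]-6-methyl-10-methylidene-12-(triethylsilyloxy)dodeca-2,3,5-trienoic acid | OC(=O)C(CO[Si](C)(C)C(C)(C)C)=[C@]=C([H])/C=C(/C)CC[C@@H](O[Si](C)(C)C(C)(C)C)C(=C)CCO[Si](CC)(CC)CC | intermediate
21 | (Ra,5Z,9R)-9-(tert-butyldimethylsilyloxy)-2-[(tert-butyldimethylsilyloxy)methyl]-12-hydroxy-6-methyl-10-methylidene-dodeca-2,3,5-trienoic acid | OC(=O)C(CO[Si](C)(C)C(C)(C)C)=[C@]=C([H])/C=C(/C)CC[C@@H](O[Si](C)(C)C(C)(C)C)C(=C)CCO | intermediate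
22 | (Ra,5Z,9R)-9-(tert-butyldimethylsilyloxy)-2-[(tert-butyldimethylsilyloxy)methyl]-6-methyl-10-methylidene-12-oxododeca-2,3,5-trienoic acid | OC(=O)C(CO[Si](C)(C)C(C)(C)C)=[C@]=C([H])/C=C(/C)CC[C@@H](O[Si](C)(C)C(C)(C)C)C(=C)CC=O | intermediate
23 | C7-palladated butenolide: acetato(2,2'-bipyridine)palladium (divalent palladium) bound to C7 of the 6R butenolide that still carries the open C8 aldehyde chain | CC(=O)O[Pd]C1=C(CO[Si](C)(C)C(C)(C)C)C(=O)O[C@@H]1/C=C(/C)CC[C@@H](O[Si](C)(C)C(C)(C)C)C(=C)CC=O.c1ccnc(c1)-c1ccccn1 | intermediate (not isolated)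
24 | (1R,6R,8S)-8-hydroxy-1,13-bis(tert-butyldimethylsilyloxy)germacra-4Z,7(11),10(14)-trien-6,12-olide | C=C1C[C@H](O)C2=C(CO[Si](C)(C)C(C)(C)C)C(=O)O[C@@H]2/C=C(/C)CC[C@H]1O[Si](C)(C)C(C)(C)C | intermediate
25 | (1R,6R,8S)-8,13-dihydroxy-1-(tert-butyldimethylsilyloxy)germacra-4Z,7(11),10(14)-trien-6,12-olide | C=C1C[C@H](O)C2=C(CO)C(=O)O[C@@H]2/C=C(/C)CC[C@H]1O[Si](C)(C)C(C)(C)C | intermediate
26 | (1R,6R,8S)-8,13-diacetoxy-1-(tert-butyldimethylsilyloxy)germacra-4Z,7(11),10(14)-trien-6,12-olide | C=C1C[C@H](OC(C)=O)C2=C(COC(C)=O)C(=O)O[C@@H]2/C=C(/C)CC[C@H]1O[Si](C)(C)C(C)(C)C | intermediate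
27 | 8α,13-diacetoxy-1β-hydroxygermacra-4,7(11),10(14)-trien-6α,12-olide, (1R,6R,8S), 4Z | C=C1C[C@H](OC(C)=O)C2=C(COC(C)=O)C(=O)O[C@@H]2/C=C(/C)CC[C@H]1O | target

**Step count and risks**

Total step count: 20. Longest linear sequence: 19 steps (steps 2 to 20, from but-3-yn-1-ol 4); 18 steps from neryl acetate 1.

The three steps most likely to fail:

Step 17 (Proposed new method). Protonolysis of the C7–Pd bond may outrun carbonyl insertion across a ten-membered transition state, so that only cycloisomerisation to an open-chain butenolide occurs; face selection at C8 may also be poor. The fallback uses known chemistry, sets out from 22 and comes back at 24. Iodolactonisation of 22 (I2, NaHCO3, MeCN/H2O, 0 °C) follows the same anti addition and axis-to-centre transfer and should give the 4-iodobutenolide aldehyde F1 with the 6R centre. An intramolecular Nozaki–Hiyama–Kishi reaction of F1 (CrCl2, NiCl2 cat., DMSO/THF, syringe-pump addition to high dilution, rt) would then pass through the alkenylchromium dichloride F2 and form the same C7–C8 bond to give 24. If the C8 face is poorly selected there, a chiral oxazoline–sulfonamide ligand on chromium would be added for reagent control.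

Step 14. The doubly activated (allylic and propargylic) carbonate may ionise towards an allylpalladium species (elimination or attack at the allylic terminus), and the centre-to-axis transfer may erode by equilibration of the allenylpalladium intermediate. The fallback sets out from 18 and comes back at 20. The alcohol 18 would be converted at −78 °C (MeSO2Cl, Et3N, THF) into the mesylate F3, which is displaced in the same flask by LiCuBr2 (CuBr·SMe2, LiBr) in an anti-SN2' sense to give the bromoallene F4. Hydroxycarbonylation of the C(sp2)–Br bond of F4 (Pd(PPh3)4, CO, i-Pr2NEt, THF/H2O), in which zerovalent palladium inserts with retention, would give the same (Ra) acid 20 without an ionisable carbonate in the presence of the catalyst.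

Step 12. Both flanks of the ketone are unsaturated, so facial discrimination by the oxazaborolidine may be poor; a C6 epimer mixture would surface as the wrong lactone epimer after step 17. The fallback sets out from 13 (with 14) and comes back at 18, leaving out 16 and 17. It is a direct catalytic asymmetric alkynylation: Me2Zn and alkyne 14 form the alkynyl(methyl)zinc F5, which adds to enal 13 in the presence of the ProPhenol ligand (2,6-bis{[2-(hydroxydiphenylmethyl)pyrrolidin-1-yl]methyl}-4-methylphenol) and Ph3P=O in toluene at 0 °C. The ligand enantiomer is the one that directs the alkynyl group to the Re face of the aldehyde carbon, which is the face that gives 6S.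

**Further compounds**

F1 | step 17 | (5R)-4-iodo-3-[(tert-butyldimethylsilyloxy)methyl]-5-[(1Z,6R)-6-(tert-butyldimethylsilyloxy)-2-methyl-7-methylidene-9-oxonon-1-en-1-yl]furan-2(5H)-one (iodobutenolide aldehyde) | IC1=C(CO[Si](C)(C)C(C)(C)C)C(=O)O[C@@H]1/C=C(/C)CC[C@@H](O[Si](C)(C)C(C)(C)C)C(=C)CC=O
F2 | step 17 | alkenylchromium dichloride derived from F1 (trivalent chromium on C7, solvent ligands not drawn) | Cl[Cr](Cl)C1=C(CO[Si](C)(C)C(C)(C)C)C(=O)O[C@@H]1/C=C(/C)CC[C@@H](O[Si](C)(C)C(C)(C)C)C(=C)CC=O
F3 | step 14 | (4S,5Z,9R)-1,9-bis(tert-butyldimethylsilyloxy)-6-methyl-10-methylidene-12-(triethylsilyloxy)dodec-5-en-2-yn-4-yl methanesulfonate | CC[Si](CC)(CC)OCCC(=C)[C@H](O[Si](C)(C)C(C)(C)C)CC/C(C)=C\[C@H](OS(C)(=O)=O)C#CCO[Si](C)(C)C(C)(C)C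
F4 | step 14 | (Ra,5Z,9R)-2-bromo-1,9-bis(tert-butyldimethylsilyloxy)-6-methyl-10-methylidene-12-(triethylsilyloxy)dodeca-2,3,5-triene (bromoallene) | BrC(CO[Si](C)(C)C(C)(C)C)=[C@]=C([H])/C=C(/C)CC[C@@H](O[Si](C)(C)C(C)(C)C)C(=C)CCO[Si](CC)(CC)CC
F5 | step 12 | [3-(tert-butyldimethylsilyloxy)prop-1-yn-1-yl](methyl)zinc | C[Zn]C#CCO[Si](C)(C)C(C)(C)C
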